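**Assumption:** methyl (R)‑glycidate (made industrially from L‑serine) is taken as a cheap commercial chiral building block; every metal catalyst named below is achiral or used as the racemate.

## Retrosynthetic overview

1. The target is the head‑to‑tail Markovnikov hydroalkoxylation dimer of (S)‑auraptenol 10. The tertiary C–O ether bond is cut first and is made last, in a photochemical cobalt‑hydride step.
2. (S)‑Auraptenol 10 comes from (S)‑meranzin 9 by epoxide → allylic alcohol isomerisation. Epoxide 9 comes from (R)‑meranzin hydrate 7 by mesylation and ring closure with inversion.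
3. Diol 7 comes from 8‑iodo‑7‑methoxycoumarin 5 and epoxy alcohol 2 by a Ni/photoredox aryl–CH2 coupling. Compound 2 comes from methyl (R)‑glycidate 1 and MeMgCl; 5 comes from umbelliferone 3.
4. Ring order: the coumarin bicycle is bought intact. The only rings handled are oxiranes: bought in 1, carried in 2, opened in step 4, re‑formed in 9, opened in step 6.

## Route

**Step 1**
Reactants: 1 methyl (R)‑glycidate
Product: 2 (R)‑2‑(oxiran‑2‑yl)propan‑2‑ol
Conditions: MeMgCl (2.3 equiv), THF, −78 → −30 °C; sat. aq NH4Cl at −30 °C; Et2O extraction, bulb‑to‑bulb distillation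
Reagents that add atoms: methylmagnesium chloride, C[Mg]Cl
Why: Double Grignard addition to the ester is far faster than epoxide opening at low temperature (the chloride Grignard limits halohydrin formation), and the oxirane stereocentre is not touched, so the purchased (R) configuration is carried over.

**Step 2**
Reactants: 3 umbelliferone
Product: 4 7‑hydroxy‑8‑iodocoumarin
Conditions: I2 (1.05 equiv), KI, 25% aq NH3, 0 °C → rt; then dil. H2SO4 to pH 3
Reagents that add atoms: iodine, II
Why: Electrophilic aromatic iodination of the phenoxide goes to C8, the position ortho to O7 and next to the ring oxygen, as is established for 7‑hydroxycoumarins.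

**Step 3**
Reactants: 4 7‑hydroxy‑8‑iodocoumarin
Product: 5 8‑iodo‑7‑methoxycoumarin
Conditions: MeI (1.5 equiv), K2CO3 (1.5 equiv), acetone, reflux
Reagents that add atoms: iodomethane, CI
Why: Williamson O‑methylation of the phenol; no other nucleophilic site is present.

**Step 4**
Reactants: 5 8‑iodo‑7‑methoxycoumarin; 2 (R)‑2‑(oxiran‑2‑yl)propan‑2‑ol (1.5 equiv)
Product: 7 (R)‑meranzin hydrate, via iodohydrin 6 (not isolated)
Conditions: NiBr2·glyme (10 mol %), dtbbpy (12 mol %), [Ir(ppy)2(dtbbpy)]PF6 (1 mol %), NaI (30 mol %), Et3N·HCl (50 mol %), Et3N (3 equiv), DMA, 450 nm LEDs, 25 °C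
Reagents that add atoms: none
Why: Ni/photoredox cross‑electrophile coupling of an aryl iodide with a terminal aliphatic epoxide, in which iodide opens the oxirane at CH2 to iodohydrin 6 and the primary radical is arylated on nickel, so the carbinol carbon is never touched and stays (R); the Ir sensitiser has a triplet energy (about 49 kcal/mol) too low to trigger coumarin [2+2] dimerisation.

**Step 5**
Reactants: 7 (R)‑meranzin hydrate
Product: 9 (S)‑meranzin, via mesylate 8 (not isolated)
Conditions: MsCl (1.1 equiv), Et3N (1.5 equiv), CH2Cl2, −10 °C; then K2CO3 (2 equiv), MeOH, 0 °C → rt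
Reagents that add atoms: none
Why: Selective sulfonylation of the secondary OH followed by intramolecular Williamson closure (3‑exo‑tet SN2) by the tertiary alkoxide inverts C2′ cleanly, turning the purchased (R) centre into the (S) epoxide.

**Step 6**
Reactants: 9 (S)‑meranzin
Product: 10 (S)‑auraptenol
Conditions: Cp2TiCl2 (10 mol %), achiral Co(II)(salen) (5 mol %), Zn (20 mol %), Et3N·HCl (1 equiv), THF, 25 °C
Reagents that add atoms: none
Why: Ti(III)/Co(II) radical redox‑relay isomerisation of an epoxide to an allylic alcohol: Cp2Ti(III) homolyses the tertiary C–O bond and Co(II) removes a methyl hydrogen atom from the tertiary radical to give the isopropenyl group, leaving the secondary C–O bond and its (S) configuration intact.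

**Step 7**
Reactants: 10 (S)‑auraptenol (two molecules)
Product: 11 target dimer CNP0142500.1, via (S)‑meranzin 9 (not isolated)
Conditions: [Ir(ppy)2(dtbbpy)]PF6 (2 mol %), achiral Co(II) complex of N,N′‑bis(3,5‑di‑tert‑butylsalicylidene)‑2,3‑dimethylbutane‑2,3‑diamine (5 mol %), 2,4,6‑collidinium triflate (20 mol %), PhCF3/HFIP 9:1, 1.0 M in 10, 450 nm LEDs, 25 °C, stopped at about 50% conversion; recovered 10 and any 9 recycled
Reagents that add atoms: none
Why: Proposed new method: a redox‑neutral photochemical cobalt‑hydride hydroalkoxylative homodimerisation of a free secondary allylic alcohol, in which Ir(III)* and Ir(II) disproportionate Co(II) into Co(III) and (with collidinium) Co(III)–H, Markovnikov hydrogen‑atom transfer to the isopropenyl group of one molecule of 10 gives the tertiary radical, Co(III) oxidises it (radical–polar crossover) to the tertiary alkyl–Co(IV)/cation, and the secondary OH of a second molecule of 10 captures it to form the hindered tert‑alkyl sec‑alkyl ether, while capture by the neighbouring OH gives epoxide 9, which the acid/HFIP medium reopens at the tertiary carbon to the same cation so both channels converge on 11; no stereocentre is created and neither carbinol C–O bond is broken, so both (S) centres are those of 10; the closest known reaction types are the Co(salen)/photoredox/Brønsted‑acid Markovnikov hydroalkoxylation of unactivated alkenes with added alcohols and the Co–H cycloisomerisation of allylic alcohols to epoxides, neither of which has been used to dimerise an allylic alcohol through its own hydroxyl.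

## Compound list

1 | methyl (2R)‑oxirane‑2‑carboxylate (methyl (R)‑glycidate) | COC(=O)[C@H]1CO1 | starting material
2 | 2‑[(2R)‑oxiran‑2‑yl]propan‑2‑ol | CC(C)(O)[C@H]1CO1 | intermediate
3 | 7‑hydroxy‑2H‑chromen‑2‑one (umbelliferone) | Oc1ccc2ccc(=O)oc2c1 | starting material
4 | 7‑hydroxy‑8‑iodo‑2H‑chromen‑2‑one | Oc1ccc2ccc(=O)oc2c1I | intermediate
5 | 8‑iodo‑7‑methoxy‑2H‑chromen‑2‑one | COc1ccc2ccc(=O)oc2c1I | intermediate
6 | (2S)‑1‑iodo‑3‑methylbutane‑2,3‑diol | CC(C)(O)[C@H](O)CI | intermediate
7 | 8‑[(2R)‑2,3‑dihydroxy‑3‑methylbutyl]‑7‑methoxy‑2H‑chromen‑2‑one ((R)‑meranzin hydrate) | CC(C)(O)[C@H](O)Cc1c(OC)ccc2ccc(=O)oc12 | intermediate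
8 | (2R)‑3‑hydroxy‑1‑(7‑methoxy‑2‑oxo‑2H‑chromen‑8‑yl)‑3‑methylbutan‑2‑yl methanesulfonate | CC(C)(O)[C@H](OS(C)(=O)=O)Cc1c(OC)ccc2ccc(=O)oc12 | intermediate
9 | 8‑{[(2S)‑3,3‑dimethyloxiran‑2‑yl]methyl}‑7‑methoxy‑2H‑chromen‑2‑one ((S)‑meranzin) | CC1(C)O[C@H]1Cc1c(OC)ccc2ccc(=O)oc12 | intermediate
10 | 8‑[(2S)‑2‑hydroxy‑3‑methylbut‑3‑en‑1‑yl]‑7‑methoxy‑2H‑chromen‑2‑one ((S)‑auraptenol) | C=C(C)[C@@H](O)Cc1c(OC)ccc2ccc(=O)oc12 | intermediate
11 | 8‑[(2S)‑2‑hydroxy‑3‑{[(2S)‑1‑(7‑methoxy‑2‑oxo‑2H‑chromen‑8‑yl)‑3‑methylbut‑3‑en‑2‑yl]oxy}‑3‑methylbutyl]‑7‑methoxy‑2H‑chromen‑2‑one | C=C(C)[C@H](Cc1c(OC)ccc2ccc(=O)oc12)OC(C)(C)[C@@H](O)Cc1c(OC)ccc2ccc(=O)oc12 | target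

## Step count and risk

Total steps: 7. Longest linear sequence: 6 (steps 2–7 from umbelliferone); step 1 runs in parallel.

The three steps most likely to fail:

**Step 7 (the proposed new dimerisation).** The risks are accumulation of epoxide 9 without reopening, hydride shift to the isopropyl ketone, over‑reaction of 11 to trimers, and sensitised coumarin photochemistry. The fallback uses known chemistry and sets out from 9 and 10, both already on the route: about one third of 9 is held back before step 6. Epoxide 9 is added slowly to 10 (3 equiv, the excess recovered) with BF3·OEt2 (10 mol %) in CH2Cl2 at −40 °C. This is the classical acid‑catalysed alcoholysis of a trisubstituted epoxide at its tertiary carbon; the secondary stereocentre is retained. It comes back to the route at 11 and needs no new compound (none F0).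

**Step 4 (Ni/photoredox coupling of a doubly ortho‑oxygenated aryl iodide).** The risks are slow radical capture at the hindered aryl–nickel centre and Giese addition of the alkyl radical to the coumarin. The fallback sets out from 2 and 5 and replaces the reductive radical coupling with a polar arylzinc/alkyl iodide Negishi coupling. Epoxide 2 is opened with LiI/AcOH in THF to iodohydrin 6, now isolated. Its diol is protected with 2,2‑dimethoxypropane/PPTS to give (S)‑4‑(iodomethyl)‑2,2,5,5‑tetramethyl‑1,3‑dioxolane F1. Iodide 5 is converted with Zn dust/LiCl in THF into (7‑methoxy‑2‑oxo‑2H‑chromen‑8‑yl)zinc iodide F2. F2 and F1 are coupled with Ni(acac)2 and 4‑(trifluoromethyl)styrene in THF/NMP at −15 °C to give (R)‑meranzin hydrate acetonide F3. Treatment with 80% aq AcOH removes the acetonide, and the route is rejoined at 7.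

**Step 6 (Ti/Co isomerisation on a coumarin substrate).** The risks are hydrogen abstraction from the carbinol C–H to give the ketone, and Co–H side reactions. The fallback sets out from 9 and uses a polar silyl‑triflate ring opening/elimination instead of the radical relay. TMSOTf with DBU in toluene at −78 → 0 °C gives (S)‑auraptenol trimethylsilyl ether F4. Dilute HCl in THF/H2O removes the silyl group, and the route is rejoined at 10.

## Further compounds

F1 | step 4 | (4S)‑4‑(iodomethyl)‑2,2,5,5‑tetramethyl‑1,3‑dioxolane | CC1(C)OC(C)(C)[C@@H](CI)O1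
F2 | step 4 | (7‑methoxy‑2‑oxo‑2H‑chromen‑8‑yl)zinc iodide | COc1ccc2ccc(=O)oc2c1[Zn]I
F3 | step 4 | 7‑methoxy‑8‑{[(4R)‑2,2,5,5‑tetramethyl‑1,3‑dioxolan‑4‑yl]methyl}‑2H‑chromen‑2‑one | CC1(C)OC(C)(C)[C@@H](Cc2c(OC)ccc3ccc(=O)oc23)O1
F4 | step 6 | 7‑methoxy‑8‑[(2S)‑3‑methyl‑2‑(trimethylsilyloxy)but‑3‑en‑1‑yl]‑2H‑chromen‑2‑one | C=C(C)[C@@H](O[Si](C)(C)C)Cc1c(OC)ccc2ccc(=O)oc12
F0 | step 7 | none | none
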